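**Retrosynthetic overview**
1. Target ⇐ removal of two MOM groups ⇐ aromatic Claisen rearrangement of the 4'-O-prenyl ether (C3' is blocked, so the 1,1-dimethylallyl group can only land on C5').
2. C3–C1' bond and the (S) centre ⇐ new enantioselective reductive Heck coupling of 7-(methoxymethoxy)-2H-chromene with a ring B aryl triflate.
3. Aryl triflate ⇐ 2,3,4-trihydroxybenzaldehyde by 4-O-benzylation, 3-O-MOM protection, 2-O-methylation, Dakin-type oxidation and triflation; ring B regiochemistry comes from the starting material.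
4. Chromene ⇐ 2,4-dihydroxybenzaldehyde by 4-O-MOM protection and Schweizer annulation.
5. Ring order: rings A and B are bought as benzaldehydes; pyran ring C is closed in step 7, before the two halves are joined.

Assumption: the SMILES descriptor corresponds to (3S) (chroman numbering O1, C2, C3, C4; ring B positions primed), and compounds 1 and 8 are taken as commercial.

**Route**

Step 1
Reactants: 1 2,3,4-trihydroxybenzaldehyde
Product: 2 4-(benzyloxy)-2,3-dihydroxybenzaldehyde
Conditions: BnBr (1.05 equiv), NaHCO3, DMF, 40 °C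
Reagents that add atoms: benzyl bromide, BrCc1ccccc1
Why: Williamson etherification under weak base alkylates only the most acidic phenol (para to the formyl group), because the 2-OH is hydrogen-bonded to the carbonyl and the 3-OH is flanked on both sides.

Step 2
Reactants: 2 4-(benzyloxy)-2,3-dihydroxybenzaldehyde
Product: 3 4-(benzyloxy)-2-hydroxy-3-(methoxymethoxy)benzaldehyde
Conditions: MOMCl (1.1 equiv), K2CO3, acetone, 0 °C to rt
Reagents that add atoms: chloromethyl methyl ether, COCCl
Why: O-alkylation (MOM acetal formation) goes to the 3-OH because the 2-OH stays locked in its chelate with the aldehyde, as in the usual 3,4-protection of 2,3,4-trihydroxyaryl carbonyl compounds.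

Step 3
Reactants: 3 4-(benzyloxy)-2-hydroxy-3-(methoxymethoxy)benzaldehyde
Product: 4 4-(benzyloxy)-2-methoxy-3-(methoxymethoxy)benzaldehyde
Conditions: MeI, K2CO3, DMF, 40 °C
Reagents that add atoms: iodomethane, CI
Why: Williamson methylation of the remaining chelated phenol installs the 2'-methoxy group.

Step 4
Reactants: 4 4-(benzyloxy)-2-methoxy-3-(methoxymethoxy)benzaldehyde
Product: 6 4-(benzyloxy)-2-methoxy-3-(methoxymethoxy)phenol, via aryl formate 5 (not isolated)
Conditions: mCPBA, CH2Cl2, 0 °C to rt; then K2CO3 (cat.), MeOH, rt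
Reagents that add atoms: meta-chloroperoxybenzoic acid, OOC(=O)c1cccc(Cl)c1
Why: Baeyer–Villiger (Dakin-type) oxidation of the electron-rich benzaldehyde proceeds with aryl migration, and methanolysis of the formate leaves a phenol on the carbon that becomes C1'.

Step 5
Reactants: 6 4-(benzyloxy)-2-methoxy-3-(methoxymethoxy)phenol
Product: 7 4-(benzyloxy)-2-methoxy-3-(methoxymethoxy)phenyl trifluoromethanesulfonate
Conditions: Tf2O, 30% aq K3PO4, toluene, 0 °C to rt
Reagents that add atoms: trifluoromethanesulfonic anhydride, O=S(=O)(OS(=O)(=O)C(F)(F)F)C(F)(F)F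
Why: O-sulfonylation of the phenoxide under biphasic conditions is fast and leaves the MOM and benzyl ethers untouched.

Step 6
Reactants: 8 2,4-dihydroxybenzaldehyde
Product: 9 2-hydroxy-4-(methoxymethoxy)benzaldehyde
Conditions: MOMCl (1.05 equiv), K2CO3, acetone, 0 °C to rt
Reagents that add atoms: chloromethyl methyl ether, COCCl
Why: O-alkylation is selective for the unchelated 4-OH over the hydrogen-bonded 2-OH.

Step 7
Reactants: 9 2-hydroxy-4-(methoxymethoxy)benzaldehyde
Product: 11 7-(methoxymethoxy)-2H-chromene, via phosphorus ylide 10 (not isolated)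
Conditions: NaH, DMF, 0 °C; then CH2=CHPPh3Br, rt to 70 °C
Reagents that add atoms: vinyltriphenylphosphonium bromide, C=C[P+](c1ccccc1)(c1ccccc1)c1ccccc1.[Br-]
Why: Schweizer reaction, in which oxa-Michael addition of the phenoxide to the vinylphosphonium salt gives an ylide that closes pyran ring C by intramolecular Wittig olefination.

Step 8
Reactants: 7 4-(benzyloxy)-2-methoxy-3-(methoxymethoxy)phenyl trifluoromethanesulfonate; 11 7-(methoxymethoxy)-2H-chromene
Product: 12 (3S)-3-[4-(benzyloxy)-2-methoxy-3-(methoxymethoxy)phenyl]-7-(methoxymethoxy)chromane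
Conditions: Pd(OAc)2 (5 mol%), DTBM-SEGPHOS (6 mol%, the enantiomer that delivers (3S)-12), HCO2Na (2 equiv), 11 (2 equiv), DMF, 60 °C
Reagents that add atoms: none
Why: Proposed new method: an enantioselective intermolecular reductive Heck (hydroarylation) of a 2H-chromene, in which the cationic aryl–palladium species from triflate 7 and the chiral bisphosphine adds syn across C3=C4 with aryl to C3 and palladium to benzylic C4 (the regiochemistry seen in racemic Heck oxyarylations of 2H-chromenes that give pterocarpans), the ligand selects the alkene face in this insertion (aryl delivery to the C3 Re face gives S), the only hydrogen on C3 is anti to palladium so β-hydride elimination is shut off and formate instead delivers hydride (decarboxylation, then C–H reductive elimination) to leave C4 as CH2; the closest known reaction types are the asymmetric hydroarylation of norbornene-type alkenes with aryl triflates and formate and the asymmetric Heck arylation of 2,3-dihydrofuran, and the ligand's sense of induction is checked on the first run.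

Step 9
Reactants: 12 (3S)-3-[4-(benzyloxy)-2-methoxy-3-(methoxymethoxy)phenyl]-7-(methoxymethoxy)chromane
Product: 13 4-[(3S)-7-(methoxymethoxy)chroman-3-yl]-3-methoxy-2-(methoxymethoxy)phenol
Conditions: H2 (1 atm), 10% Pd/C, EtOAc/MeOH, rt
Reagents that add atoms: none
Why: Hydrogenolysis of the benzyl ether frees only the 4'-OH, with MOM ethers, the chroman C–O bonds and the C3 centre unaffected.

Step 10
Reactants: 13 4-[(3S)-7-(methoxymethoxy)chroman-3-yl]-3-methoxy-2-(methoxymethoxy)phenol
Product: 14 (3S)-3-[2-methoxy-3-(methoxymethoxy)-4-(3-methylbut-2-en-1-yloxy)phenyl]-7-(methoxymethoxy)chromane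
Conditions: prenyl bromide, K2CO3, acetone, reflux
Reagents that add atoms: 1-bromo-3-methylbut-2-ene, CC(C)=CCBr
Why: Williamson etherification by SN2 attack of the single free phenoxide on the primary allylic bromide.

Step 11
Reactants: 14 (3S)-3-[2-methoxy-3-(methoxymethoxy)-4-(3-methylbut-2-en-1-yloxy)phenyl]-7-(methoxymethoxy)chromane
Product: 16 4-[(3S)-7-(methoxymethoxy)chroman-3-yl]-3-methoxy-2-(methoxymethoxy)-6-(2-methylbut-3-en-2-yl)phenol, via ortho-dienone 15 (not isolated)
Conditions: PhNEt2, 190 °C, 2 h, sealed tube under Ar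
Reagents that add atoms: none
Why: Aromatic Claisen rearrangement, a [3,3] shift to C5' (the only ortho carbon bearing hydrogen, C3' carrying OMOM) that inverts the allyl unit to the 1,1-dimethylallyl group, followed by tautomerisation of the dienone to the phenol; C3 is not involved.

Step 12
Reactants: 16 4-[(3S)-7-(methoxymethoxy)chroman-3-yl]-3-methoxy-2-(methoxymethoxy)-6-(2-methylbut-3-en-2-yl)phenol
Product: 17 (3S)-3-[3,4-dihydroxy-2-methoxy-5-(2-methylbut-3-en-2-yl)phenyl]chroman-7-ol
Conditions: 3 M aq HCl, MeOH, 45 °C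
Reagents that add atoms: none
Why: Acid-catalysed methanolysis of the two MOM acetals, mild enough to leave the monosubstituted alkene, the methyl ether and the C3 centre intact.

**Compound list**
1 | 2,3,4-trihydroxybenzaldehyde | O=Cc1ccc(O)c(O)c1O | starting material
2 | 4-(benzyloxy)-2,3-dihydroxybenzaldehyde | O=Cc1ccc(OCc2ccccc2)c(O)c1O | intermediate
3 | 4-(benzyloxy)-2-hydroxy-3-(methoxymethoxy)benzaldehyde | O=Cc1ccc(OCc2ccccc2)c(OCOC)c1O | intermediate
4 | 4-(benzyloxy)-2-methoxy-3-(methoxymethoxy)benzaldehyde | O=Cc1ccc(OCc2ccccc2)c(OCOC)c1OC | intermediate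
5 | 4-(benzyloxy)-2-methoxy-3-(methoxymethoxy)phenyl formate (not isolated) | O=COc1ccc(OCc2ccccc2)c(OCOC)c1OC | intermediate
6 | 4-(benzyloxy)-2-methoxy-3-(methoxymethoxy)phenol | Oc1ccc(OCc2ccccc2)c(OCOC)c1OC | intermediate
7 | 4-(benzyloxy)-2-methoxy-3-(methoxymethoxy)phenyl trifluoromethanesulfonate | O=S(=O)(Oc1ccc(OCc2ccccc2)c(OCOC)c1OC)C(F)(F)F | intermediate
8 | 2,4-dihydroxybenzaldehyde | O=Cc1ccc(O)cc1O | starting material
9 | 2-hydroxy-4-(methoxymethoxy)benzaldehyde | O=Cc1ccc(OCOC)cc1O | intermediate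
10 | {2-[2-formyl-5-(methoxymethoxy)phenoxy]ethylidene}triphenylphosphorane (not isolated) | O=Cc1ccc(OCOC)cc1OCC=P(c1ccccc1)(c1ccccc1)c1ccccc1 | intermediate
11 | 7-(methoxymethoxy)-2H-chromene | COCOc1ccc2C=CCOc2c1 | intermediate
12 | (3S)-3-[4-(benzyloxy)-2-methoxy-3-(methoxymethoxy)phenyl]-7-(methoxymethoxy)chromane | COc1c(OCOC)c(OCc2ccccc2)ccc1[C@H]1COc2cc(OCOC)ccc2C1 | intermediate
13 | 4-[(3S)-7-(methoxymethoxy)chroman-3-yl]-3-methoxy-2-(methoxymethoxy)phenol | COc1c(OCOC)c(O)ccc1[C@H]1COc2cc(OCOC)ccc2C1 | intermediate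
14 | (3S)-3-[2-methoxy-3-(methoxymethoxy)-4-(3-methylbut-2-en-1-yloxy)phenyl]-7-(methoxymethoxy)chromane | COc1c(OCOC)c(OCC=C(C)C)ccc1[C@H]1COc2cc(OCOC)ccc2C1 | intermediate
15 | 4-[(3S)-7-(methoxymethoxy)chroman-3-yl]-3-methoxy-2-(methoxymethoxy)-6-(2-methylbut-3-en-2-yl)cyclohexa-2,4-dien-1-one, epimers at C6 (not isolated) | COC1=C(OCOC)C(=O)C(C(C)(C)C=C)C=C1[C@H]1COc2cc(OCOC)ccc2C1 | intermediate
16 | 4-[(3S)-7-(methoxymethoxy)chroman-3-yl]-3-methoxy-2-(methoxymethoxy)-6-(2-methylbut-3-en-2-yl)phenol | COc1c(OCOC)c(O)c(C(C)(C)C=C)cc1[C@H]1COc2cc(OCOC)ccc2C1 | intermediate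
17 | (3S)-3-[3,4-dihydroxy-2-methoxy-5-(2-methylbut-3-en-2-yl)phenyl]chroman-7-ol | C=CC(C)(C)c1cc([C@H]2COc3cc(O)ccc3C2)c(OC)c(O)c1O | target

**Step count and risks**
Total steps: 12. Longest linear sequence: 10 (steps 1–5, then 8–12).

Step 8 (the proposed new reaction) is the most likely to fail. The likely failure modes are formate reduction of the aryl–palladium species to the arene before insertion, ring opening of the allylic C2–O bond by zerovalent palladium, and low enantioselectivity. The fallback uses only known chemistry; it sets out from 7 and returns to the route at 13. Commercial 7-hydroxychroman-4-one (O=C1CCOc2cc(O)ccc12) is protected with MOMCl and K2CO3 in acetone to give 7-(methoxymethoxy)chroman-4-one F1. Palladium-catalysed ketone α-arylation of F1 with triflate 7 (Pd(OAc)2, XPhos, K3PO4, toluene, 90 °C) gives racemic 3-[4-(benzyloxy)-2-methoxy-3-(methoxymethoxy)phenyl]-7-(methoxymethoxy)chroman-4-one F2. Asymmetric transfer hydrogenation with dynamic kinetic resolution (RuCl[(S,S)-TsDPEN](p-cymene), HCO2H/Et3N, EtOAc, 40 °C) reduces the ketone while the labile C3 centre equilibrates, giving cis-(3S,4S)-3-[4-(benzyloxy)-2-methoxy-3-(methoxymethoxy)phenyl]-7-(methoxymethoxy)chroman-4-ol F3. Hydrogenolysis (H2, Pd/C, EtOH, AcOH cat.) removes the benzylic 4-OH and the benzyl ether together and gives 13.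

Step 11 (Claisen rearrangement) may give abnormal-Claisen isomers, loss of the prenyl group, or cyclisation of the product phenol onto the new alkene at 190 °C. The fallback sets out from 13 and returns at 17. Amine-catalysed ortho-bromination of the free phenol (NBS, iPr2NH cat., CH2Cl2, −40 °C; these conditions favour the phenol ring over ring A) gives 6-bromo-4-[(3S)-7-(methoxymethoxy)chroman-3-yl]-3-methoxy-2-(methoxymethoxy)phenol F4. MOM protection (MOMCl, K2CO3, acetone) gives (3S)-3-[5-bromo-2-methoxy-3,4-bis(methoxymethoxy)phenyl]-7-(methoxymethoxy)chromane F5. A ligand-controlled branch-selective (γ-selective) Suzuki–Miyaura coupling with prenylboronic acid pinacol ester (Pd(OAc)2, bulky biarylphosphine, K3PO4, THF/H2O, 40 °C) gives (3S)-3-[2-methoxy-3,4-bis(methoxymethoxy)-5-(2-methylbut-3-en-2-yl)phenyl]-7-(methoxymethoxy)chromane F6. Its three MOM groups are removed under the step 12 conditions to give 17.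

Step 7 (Schweizer annulation) can give modest yields with electron-rich salicylaldehydes, and the chromene is prone to polymerise. The fallback sets out from 9 and returns at 11. O-Allylation (allyl bromide, K2CO3, acetone) gives 2-(allyloxy)-4-(methoxymethoxy)benzaldehyde F7. Wittig methylenation (Ph3PCH3Br, KOtBu, THF, 0 °C) gives 2-(allyloxy)-4-(methoxymethoxy)-1-vinylbenzene F8. Ring-closing metathesis with the second-generation Grubbs catalyst, RuCl2(=CHPh)(H2IMes)(PCy3) (CH2Cl2, 40 °C), closes ring C and gives 11.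

**Further compounds**
F1 | step 8 | 7-(methoxymethoxy)chroman-4-one | COCOc1ccc2C(=O)CCOc2c1
F2 | step 8 | racemic 3-[4-(benzyloxy)-2-methoxy-3-(methoxymethoxy)phenyl]-7-(methoxymethoxy)chroman-4-one | COCOc1ccc2C(=O)C(COc2c1)c1ccc(OCc2ccccc2)c(OCOC)c1OC
F3 | step 8 | (3S,4S)-3-[4-(benzyloxy)-2-methoxy-3-(methoxymethoxy)phenyl]-7-(methoxymethoxy)chroman-4-ol | O[C@H]1[C@@H](c2ccc(OCc3ccccc3)c(OCOC)c2OC)COc2cc(OCOC)ccc21
F4 | step 11 | 6-bromo-4-[(3S)-7-(methoxymethoxy)chroman-3-yl]-3-methoxy-2-(methoxymethoxy)phenol | COc1c(OCOC)c(O)c(Br)cc1[C@H]1COc2cc(OCOC)ccc2C1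
F5 | step 11 | (3S)-3-[5-bromo-2-methoxy-3,4-bis(methoxymethoxy)phenyl]-7-(methoxymethoxy)chromane | COc1c(OCOC)c(OCOC)c(Br)cc1[C@H]1COc2cc(OCOC)ccc2C1
F6 | step 11 | (3S)-3-[2-methoxy-3,4-bis(methoxymethoxy)-5-(2-methylbut-3-en-2-yl)phenyl]-7-(methoxymethoxy)chromane | COc1c(OCOC)c(OCOC)c(C(C)(C)C=C)cc1[C@H]1COc2cc(OCOC)ccc2C1
F7 | step 7 | 2-(allyloxy)-4-(methoxymethoxy)benzaldehyde | C=CCOc1cc(OCOC)ccc1C=O
F8 | step 7 | 2-(allyloxy)-4-(methoxymethoxy)-1-vinylbenzene | C=CCOc1cc(OCOC)ccc1C=C
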